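**Plan**

- Retrosynthesis: cut the aroyl C–C(aryl) bond (aryl Grignard + C4 aldehyde), trace that aldehyde carbon back to an exocyclic C4=CH2, raise ring carbon C5 to a lactone carbonyl, then cut O1–C5 (acyl) and C2–C3 together to give 3,4,5-trimethoxybenzaldehyde and a 2-(methoxycarbonyl)allylboronate, itself cut at Cα–CH2B and Cβ–CH2O back to methyl propiolate.
- Enabling feature: in the oxolane, C2 (aryl, bonded to O1) and C3 (CH2OH) are a syn carbinol/branch pair, C5 can sit at the lactone oxidation level, and C4 can carry the methylene that ends as the aroyl carbonyl carbon.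
- Forward: a three-component carbocupration/alkylation gives the allylboronate; allylboration/lactonisation forms C2–C3 and closes the only ring as an α-methylene lactone; reduction to the diol and SN2 re-closure at C5 bring the ring to the ether level; the exocyclic CH2 is hydroborated, oxidised, arylated and oxidised again; C4 is equilibrated and the PMB ether (PMB = 4-methoxybenzyl) removed.
- Stereochemistry: C2 (absolute) from a chiral phosphoric acid; C3 (relative to C2) from the alkene geometry of the boronate through a chair transition state; C4 by thermodynamic epimerisation α to the ketone after C2 and C3 are fixed.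

Key step: step 3

Remark: ring atoms are numbered O1, C2 (aryl), C3 (CH2OH), C4 (aroyl), C5 (CH2); the sense of induction of TRIP with the ester-bearing boronate is assumed to follow that established for allyl- and crotyl-Bpin, and the (R)-acid would be used instead if it proved reversed.

Step 1
Reactants: 1 4-methoxybenzyl alcohol; 2 tributyl(iodomethyl)stannane
Product: 3 tributyl{[(4-methoxybenzyl)oxy]methyl}stannane
Conditions: NaH, THF/DMF, 0 °C; then 2, 0 °C → rt
Reagents that add atoms: none
Why: Williamson ether synthesis, in which the sodium alkoxide of 1 displaces iodide from the unhindered primary carbon of 2 by SN2, the usual entry to alkoxymethylstannanes.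

Step 2
Reactants: 3 tributyl{[(4-methoxybenzyl)oxy]methyl}stannane; 4 methyl propiolate; 5 2-(iodomethyl)-4,4,5,5-tetramethyl-1,3,2-dioxaborolane
Product: 9 methyl (E)-4-[(4-methoxybenzyl)oxy]-2-[(4,4,5,5-tetramethyl-1,3,2-dioxaborolan-2-yl)methyl]but-2-enoate (CH2B cis to CH2OPMB), via alkoxymethyllithium 6 (not isolated), via lithium dialkylcuprate 7 (not isolated), via (Z)-alkenylcuprate 8 (not isolated)
Conditions: 3 (2 equiv), n-BuLi, THF, −78 °C; CuBr·SMe2 (1 equiv), −78 °C; 4 (1 equiv), −78 °C; HMPA then 5, −78 → 0 °C; aq NH4Cl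
Reagents that add atoms: none
Why: Tin–lithium exchange gives alkoxymethyllithium 6, whose Gilman cuprate 7 adds syn across the propiolate at −78 °C (carbocupration) so that copper and CH2OPMB are cis in 8, and alkylation of this alkenylcopper by the highly SN2-reactive iodomethylboronate proceeds with retention, the known three-component route to 2-alkoxycarbonyl allylboronates, which fixes CH2B cis to CH2OPMB.

Step 3
Reactants: 9 methyl (E)-4-[(4-methoxybenzyl)oxy]-2-[(pinacolboryl)methyl]but-2-enoate; 10 3,4,5-trimethoxybenzaldehyde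
Product: 12 (4S,5S)-4-{[(4-methoxybenzyl)oxy]methyl}-3-methylidene-5-(3,4,5-trimethoxyphenyl)oxolan-2-one (4,5-cis), via open-chain syn pinacol borate 11 (not isolated)
Conditions: (S)-TRIP (10 mol %), 4 Å MS, toluene, 0 °C → rt; then 45 °C
Reagents that add atoms: none
Why: The phosphoric acid hydrogen-bonds to a dioxaborolane oxygen (P–OH) and to the formyl C–H (P=O), and the boron-bound aldehyde and the allyl unit combine through a closed, chair-like six-membered transition state that forms C2–C3 with allylic transposition and leaves borate 11, whose benzylic B–O oxygen then attacks the neighbouring methyl ester to form O1–C5. The closest known reaction type is the Brønsted acid-catalysed allylboration of aldehydes with 2-alkoxycarbonyl allylboronates to α-methylene-γ-butyrolactones, run here under the chiral phosphoric acid catalysis established for allyl- and crotylboration with pinacol boronates. The oxolanone ring closes by 5-exo-trig acyl substitution (lactonisation) with loss of MeO–Bpin. C3 is set relative to C2 by the alkene geometry of 9: with the aryl group equatorial and the CH2OPMB group, cis to CH2B, forced axial in the chair, the syn adduct and therefore the 4,5-cis lactone should result, while C2 is set in the absolute sense by the catalyst, the (S)-acid being expected to direct attack to the Si face of the aldehyde. The step needs syn over anti selectivity and an intact benzylic C–O bond, secured by the geometrically pure trisubstituted alkene reacting only through the closed transition state and by an acid too weak to ionise the trimethoxybenzylic position.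

Step 4
Reactants: 12 (4S,5S)-lactone
Product: 13 (1S,2S)-2-{[(4-methoxybenzyl)oxy]methyl}-3-methylidene-1-(3,4,5-trimethoxyphenyl)butane-1,4-diol
Conditions: DIBAL-H (4 equiv), CH2Cl2, −78 → 0 °C; Rochelle salt work-up
Reagents that add atoms: none
Why: DIBAL-H reduction of the lactone proceeds by 1,2-hydride addition through the lactol to the allylic/benzylic 1,4-diol, avoids the conjugate reduction that LiAlH4 can cause on α-methylene lactones and touches neither stereocentre.

Step 5
Reactants: 13 (1S,2S)-diol
Product: 15 (2S,3S)-3-{[(4-methoxybenzyl)oxy]methyl}-4-methylidene-2-(3,4,5-trimethoxyphenyl)oxolane (2,3-cis), via primary allylic tosylate 14 (not isolated)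
Conditions: NaH (2.5 equiv), THF, 0 °C; TsCl (1.0 equiv, slow addition), 0 °C → rt
Reagents that add atoms: none
Why: Intramolecular Williamson etherification, in which the unhindered primary allylic alkoxide is sulfonylated in preference to the flanked benzylic one and the latter closes the ring by 5-exo-tet displacement (SN2 and SN2′ give the same product), so the C2–O bond is never broken and C2 and C3 are retained.

Step 6
Reactants: 15 (2S,3S)-4-methylidene oxolane
Product: 17 [(3R,4S,5S)-4-{[(4-methoxybenzyl)oxy]methyl}-5-(3,4,5-trimethoxyphenyl)oxolan-3-yl]methanol (all-cis), via B-alkyl-9-BBN adduct 16 (not isolated)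
Conditions: 9-BBN, THF, 0 °C → rt; then aq NaOH, H2O2, 0 °C → rt
Reagents that add atoms: hydrogen peroxide, OO
Why: Hydroboration–oxidation of the 1,1-disubstituted alkene places boron on the exocyclic carbon and oxidation with retention gives the primary alcohol; 9-BBN should add from the face opposite the C2 aryl and C3 CH2OPMB groups and so give mainly the all-cis C4 epimer, which is immaterial because C4 is equilibrated in step 10.

Step 7
Reactants: 17 all-cis primary alcohol
Product: 18 (3S,4S,5S)-4-{[(4-methoxybenzyl)oxy]methyl}-5-(3,4,5-trimethoxyphenyl)oxolane-3-carbaldehyde (all-cis)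
Conditions: Dess–Martin periodinane, NaHCO3, CH2Cl2, 0 °C → rt
Reagents that add atoms: none
Why: Dess–Martin oxidation converts the primary alcohol into the aldehyde under buffered, nearly neutral conditions that spare the PMB ether and the electron-rich arenes.

Step 8
Reactants: 18 all-cis aldehyde; 19 5-bromo-1,2,3-trimethoxybenzene
Product: 21 [(3S,4S,5S)-4-{[(4-methoxybenzyl)oxy]methyl}-5-(3,4,5-trimethoxyphenyl)oxolan-3-yl](3,4,5-trimethoxyphenyl)methanol (both carbinol epimers), via 3,4,5-trimethoxyphenylmagnesium bromide 20 (not isolated)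
Conditions: 19, Mg, I2 (cat.), THF, reflux; then 18, −78 → 0 °C
Reagents that add atoms: none
Why: Grignard addition of the aryl nucleophile to the aldehyde gives the carbinol, whose configuration (like any epimerisation at C4) is irrelevant because the carbinol is oxidised next and C4 is equilibrated afterwards.

Step 9
Reactants: 21 secondary benzylic alcohol
Product: 22 [(3S,4S,5S)-4-{[(4-methoxybenzyl)oxy]methyl}-5-(3,4,5-trimethoxyphenyl)oxolan-3-yl](3,4,5-trimethoxyphenyl)methanone (all-cis)
Conditions: Dess–Martin periodinane, NaHCO3, CH2Cl2, rt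
Reagents that add atoms: none
Why: Dess–Martin oxidation of the secondary benzylic alcohol gives the aryl ketone without acid or base strong enough to disturb C2 or C3.

Step 10
Reactants: 22 all-cis ketone
Product: 23 [(3R,4S,5S)-4-{[(4-methoxybenzyl)oxy]methyl}-5-(3,4,5-trimethoxyphenyl)oxolan-3-yl](3,4,5-trimethoxyphenyl)methanone (aryl and CH2OPMB cis, aroyl trans to CH2OPMB)
Conditions: DBU, toluene, 50 °C
Reagents that add atoms: none
Why: Thermodynamic epimerisation through the ketone enolate should move the aroyl group from the congested all-cis arrangement to the face opposite CH2OPMB, while C2 and C3 carry no acidic hydrogen and loss of the ring alkoxide from the enolate (the reverse of a 5-endo-trig closure) is stereoelectronically disfavoured.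

Step 11
Reactants: 23 trans ketone PMB ether
Product: 24 [(3R,4S,5S)-4-(hydroxymethyl)-5-(3,4,5-trimethoxyphenyl)oxolan-3-yl](3,4,5-trimethoxyphenyl)methanone (target)
Conditions: DDQ, CH2Cl2/pH 7 buffer (10:1), 0 °C → rt
Reagents that add atoms: none
Why: Oxidative PMB cleavage (benzylic hydride abstraction by DDQ, then hydrolysis of the oxocarbenium ion) runs at neutral pH and should take the exposed, para-methoxy-activated benzyl ether faster than the hindered ring C2–H, which avoids the acid that would ionise the C2–O1 bond and the base that would expose C4 to enolisation once the hydroxyl is free.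

**Compound list**

1 | 4-methoxybenzyl alcohol | COc1ccc(CO)cc1 | starting material
2 | tributyl(iodomethyl)stannane | CCCC[Sn](CCCC)(CCCC)CI | starting material
3 | tributyl{[(4-methoxybenzyl)oxy]methyl}stannane | CCCC[Sn](CCCC)(CCCC)COCc1ccc(OC)cc1 | intermediate
4 | methyl propiolate | C#CC(=O)OC | starting material
5 | 2-(iodomethyl)-4,4,5,5-tetramethyl-1,3,2-dioxaborolane | CC1(C)OB(CI)OC1(C)C | starting material
6 | {[(4-methoxybenzyl)oxy]methyl}lithium | [Li]COCc1ccc(OC)cc1 | intermediate (not isolated)
7 | lithium bis{[(4-methoxybenzyl)oxy]methyl}cuprate | [Li+].COc1ccc(COC[Cu-]COCc2ccc(OC)cc2)cc1 | intermediate (not isolated)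
8 | lithium {(Z)-1-methoxy-4-[(4-methoxybenzyl)oxy]-1-oxobut-2-en-2-yl}{[(4-methoxybenzyl)oxy]methyl}cuprate (Cu cis to CH2OPMB) | [Li+].COC(=O)/C([Cu-]COCc1ccc(OC)cc1)=C/COCc1ccc(OC)cc1 | intermediate (not isolated)
9 | methyl (E)-4-[(4-methoxybenzyl)oxy]-2-[(4,4,5,5-tetramethyl-1,3,2-dioxaborolan-2-yl)methyl]but-2-enoate | COC(=O)/C(CB1OC(C)(C)C(C)(C)O1)=C/COCc1ccc(OC)cc1 | intermediate
10 | 3,4,5-trimethoxybenzaldehyde | COc1cc(C=O)cc(OC)c1OC | starting material
11 | methyl (3S,4S)-3-{[(4-methoxybenzyl)oxy]methyl}-2-methylidene-4-[(4,4,5,5-tetramethyl-1,3,2-dioxaborolan-2-yl)oxy]-4-(3,4,5-trimethoxyphenyl)butanoate | COC(=O)C(=C)[C@@H](COCc1ccc(OC)cc1)[C@H](OB1OC(C)(C)C(C)(C)O1)c1cc(OC)c(OC)c(OC)c1 | intermediate (not isolated)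
12 | (4S,5S)-4-{[(4-methoxybenzyl)oxy]methyl}-3-methylidene-5-(3,4,5-trimethoxyphenyl)oxolan-2-one | C=C1C(=O)O[C@H](c2cc(OC)c(OC)c(OC)c2)[C@@H]1COCc1ccc(OC)cc1 | intermediate
13 | (1S,2S)-2-{[(4-methoxybenzyl)oxy]methyl}-3-methylidene-1-(3,4,5-trimethoxyphenyl)butane-1,4-diol | C=C(CO)[C@@H](COCc1ccc(OC)cc1)[C@H](O)c1cc(OC)c(OC)c(OC)c1 | intermediate
14 | (3S,4S)-4-hydroxy-3-{[(4-methoxybenzyl)oxy]methyl}-2-methylidene-4-(3,4,5-trimethoxyphenyl)butyl 4-methylbenzenesulfonate | C=C(COS(=O)(=O)c1ccc(C)cc1)[C@@H](COCc1ccc(OC)cc1)[C@H](O)c1cc(OC)c(OC)c(OC)c1 | intermediate (not isolated)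
15 | (2S,3S)-3-{[(4-methoxybenzyl)oxy]methyl}-4-methylidene-2-(3,4,5-trimethoxyphenyl)oxolane | C=C1CO[C@H](c2cc(OC)c(OC)c(OC)c2)[C@@H]1COCc1ccc(OC)cc1 | intermediate
16 | 9-{[(3S,4S,5S)-4-{[(4-methoxybenzyl)oxy]methyl}-5-(3,4,5-trimethoxyphenyl)oxolan-3-yl]methyl}-9-borabicyclo[3.3.1]nonane | C1CC2CCCC(C1)B2C[C@@H]1CO[C@H](c2cc(OC)c(OC)c(OC)c2)[C@@H]1COCc1ccc(OC)cc1 | intermediate (not isolated)
17 | [(3R,4S,5S)-4-{[(4-methoxybenzyl)oxy]methyl}-5-(3,4,5-trimethoxyphenyl)oxolan-3-yl]methanol (all-cis, expected main C4 epimer) | OC[C@@H]1CO[C@H](c2cc(OC)c(OC)c(OC)c2)[C@@H]1COCc1ccc(OC)cc1 | intermediate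
18 | (3S,4S,5S)-4-{[(4-methoxybenzyl)oxy]methyl}-5-(3,4,5-trimethoxyphenyl)oxolane-3-carbaldehyde (all-cis) | O=C[C@@H]1CO[C@H](c2cc(OC)c(OC)c(OC)c2)[C@@H]1COCc1ccc(OC)cc1 | intermediate
19 | 5-bromo-1,2,3-trimethoxybenzene | COc1cc(Br)cc(OC)c1OC | starting material
20 | 3,4,5-trimethoxyphenylmagnesium bromide | COc1cc([Mg]Br)cc(OC)c1OC | intermediate (not isolated)
21 | [(3S,4S,5S)-4-{[(4-methoxybenzyl)oxy]methyl}-5-(3,4,5-trimethoxyphenyl)oxolan-3-yl](3,4,5-trimethoxyphenyl)methanol (carbinol centre undefined, both epimers) | OC(c1cc(OC)c(OC)c(OC)c1)[C@@H]1CO[C@H](c2cc(OC)c(OC)c(OC)c2)[C@@H]1COCc1ccc(OC)cc1 | intermediate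
22 | [(3S,4S,5S)-4-{[(4-methoxybenzyl)oxy]methyl}-5-(3,4,5-trimethoxyphenyl)oxolan-3-yl](3,4,5-trimethoxyphenyl)methanone (all-cis) | O=C(c1cc(OC)c(OC)c(OC)c1)[C@@H]1CO[C@H](c2cc(OC)c(OC)c(OC)c2)[C@@H]1COCc1ccc(OC)cc1 | intermediate
23 | [(3R,4S,5S)-4-{[(4-methoxybenzyl)oxy]methyl}-5-(3,4,5-trimethoxyphenyl)oxolan-3-yl](3,4,5-trimethoxyphenyl)methanone | O=C(c1cc(OC)c(OC)c(OC)c1)[C@H]1CO[C@H](c2cc(OC)c(OC)c(OC)c2)[C@@H]1COCc1ccc(OC)cc1 | intermediate
24 | [(3R,4S,5S)-4-(hydroxymethyl)-5-(3,4,5-trimethoxyphenyl)oxolan-3-yl](3,4,5-trimethoxyphenyl)methanone | COc1cc(C(=O)[C@H]2CO[C@H](c3cc(OC)c(OC)c(OC)c3)[C@@H]2CO)cc(OC)c1OC | target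

**Step count**

Total: 11 steps. Longest linear sequence: 11 steps (steps 1–11 from 1 and 2; compounds 4, 5, 10 and 19 enter as purchased).

**Steps most likely to fail**

Step 3. The electron-poor, ester-bearing boronate may be activated too weakly by the phosphoric acid. The reaction would then have to be forced thermally and facial selectivity would be lost, or a stronger acid would begin to ionise the benzylic C–O bond. Fallback: absolute control is moved from the catalyst to a chiral ester that is expelled in the lactonisation. Setting out from stannane 3 (cuprate 7 made as in step 2), carbocupration of 8-phenylmenthyl prop-2-ynoate F1 (from propiolic acid and the 8-phenylmenthol enantiomer that gives (4S,5S)-12, DCC, cat. DMAP, CH2Cl2, −20 °C) and trapping with 5 should give the 8-phenylmenthyl (E)-4-[(4-methoxybenzyl)oxy]-2-[(pinacolboryl)methyl]but-2-enoate F2. Its Sc(OTf)3-catalysed addition to aldehyde 10 (toluene, −78 °C → rt) is a known auxiliary-controlled form of this allylboration and comes back to the route at lactone 12.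

Step 2. The α-alkoxymethyl copper species may decompose before it adds, or the α-ester alkenylcopper may lose its geometry through the allenoate during a slow alkylation. Fallback: the same boronate is built without organocopper chemistry, setting out from 4-methoxybenzyl alcohol 1. O-Allylation (NaH, allyl bromide, THF) gives allyl 4-methoxybenzyl ether F3. Lemieux–Johnson cleavage (OsO4 cat., NaIO4, 2,6-lutidine, dioxane/H2O) gives [(4-methoxybenzyl)oxy]acetaldehyde F4. A Morita–Baylis–Hillman reaction with methyl acrylate (DABCO) gives racemic methyl 3-hydroxy-4-[(4-methoxybenzyl)oxy]-2-methylidenebutanoate F5, and acetylation (Ac2O, DMAP) gives methyl 3-acetoxy-4-[(4-methoxybenzyl)oxy]-2-methylidenebutanoate F6. Palladium-catalysed SN2′ borylation of F6 (Pd2(dba)3, B2pin2, toluene, 50 °C) is expected, as with related Baylis–Hillman acetates, to place the substituent trans to the ester and so return to boronate 9.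

Step 5. The sulfonyl chloride may also engage the benzylic alkoxide, whose electron-rich sulfonate would ionise and scramble C2. Fallback: the ring is closed in a mode where the benzylic oxygen can act only as the nucleophile, setting out from diol 13. Selective acylation of the primary allylic hydroxyl (ClCO2Me, pyridine, CH2Cl2, −20 °C) gives (3S,4S)-4-hydroxy-3-{[(4-methoxybenzyl)oxy]methyl}-2-methylidene-4-(3,4,5-trimethoxyphenyl)butyl methyl carbonate F7. Pd(PPh3)4 in THF then ionises it to a 2-substituted π-allyl complex with two equivalent CH2 termini, which the benzylic hydroxyl captures (Tsuji–Trost etherification) to return to oxolane 15.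

**Further compounds**

F1 | step 3 | 8-phenylmenthyl prop-2-ynoate (one enantiomer; auxiliary stereochemistry not shown here or in F2) | CC(C)(c1ccccc1)C1CCC(C)CC1OC(=O)C#C
F2 | step 3 | 8-phenylmenthyl (E)-4-[(4-methoxybenzyl)oxy]-2-[(4,4,5,5-tetramethyl-1,3,2-dioxaborolan-2-yl)methyl]but-2-enoate | CC(C)(c1ccccc1)C1CCC(C)CC1OC(=O)/C(CB1OC(C)(C)C(C)(C)O1)=C/COCc1ccc(OC)cc1
F3 | step 2 | allyl 4-methoxybenzyl ether | C=CCOCc1ccc(OC)cc1
F4 | step 2 | [(4-methoxybenzyl)oxy]acetaldehyde | O=CCOCc1ccc(OC)cc1
F5 | step 2 | methyl 3-hydroxy-4-[(4-methoxybenzyl)oxy]-2-methylidenebutanoate (racemic) | COC(=O)C(=C)C(O)COCc1ccc(OC)cc1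
F6 | step 2 | methyl 3-acetoxy-4-[(4-methoxybenzyl)oxy]-2-methylidenebutanoate (racemic) | COC(=O)C(=C)C(OC(C)=O)COCc1ccc(OC)cc1
F7 | step 5 | (3S,4S)-4-hydroxy-3-{[(4-methoxybenzyl)oxy]methyl}-2-methylidene-4-(3,4,5-trimethoxyphenyl)butyl methyl carbonate | C=C(COC(=O)OC)[C@@H](COCc1ccc(OC)cc1)[C@H](O)c1cc(OC)c(OC)c(OC)c1
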